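**Plan**

Retrosynthetic cuts, in order: the bond from the bridging CH2 to C3 of the pyranone and the bond from that CH2 to C5 of the benzofuran; the isopropenyl C=C (back to a tertiary alcohol); Cα–H and Cβ–H of the C7 2-methylbutanoyl chain (back to the (E)-2-methylbut-2-enoyl ketone); its Cα=Cβ bond (aldol with acetaldehyde); O1–C2 of the dihydrofuran; C3–C3a (Claisen shift); the aryl–acyl bond.
Forward: the benzene ring of phloroglucinol is propanoylated, bis-MOM protected and ortho-prenylated. The dihydrofuran ring then closes 5-exo on an epoxide, and the chain is extended to the enone, hydrogenated, dehydrated and deprotected. The pyranone ring, made separately from pentan-3-one and malonyl dichloride, is joined last through the CH2 bridge.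
Stereochemistry: C2 comes from a Shi epoxidation, giving an (R)-epoxide that is inverted to (S) in the ring closure. Cα of the side chain comes from a ligand-controlled iridium hydrogenation.
Enabling feature: the only stereocentre of the C7 acyl chain is an enolisable CH next to the aryl ketone C=O, so it can be carried as a Cα=Cβ double bond that has no configuration to lose. On the benzene ring this ketone lies between O1 (locked in the dihydrofuran ring) and the C6 oxygen (a MOM ether), so the enone cannot close to a chromanone. With the isopropenyl carbons stored as C(OH)Me2, it is also the only alkene present when hydrogen is added.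

Key step: step 10

Assumption: the (S)-configured tBu-PHOX ligand is taken to deliver the (S)-ketone. The sense of induction is to be checked on a small sample of the enone before scale-up, and the equally available (R)-ligand is used if it proves opposite.

**Route**

Step 1
Reactants: 1 phloroglucinol; 2 propanoyl chloride
Product: 3 1-(2,4,6-trihydroxyphenyl)propan-1-one
Conditions: AlCl3 (3.5 equiv), CH2Cl2–MeNO2, 0 to 40 °C; aq HCl
Reagents that add atoms: none
Why: Friedel–Crafts acylation of the threefold-activated, symmetrical ring can give only one mono-ketone, and the new acyl group, held as its aluminium chelate, suppresses a second acylation.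

Step 2
Reactants: 3 1-(2,4,6-trihydroxyphenyl)propan-1-one
Product: 4 1-[2-hydroxy-4,6-bis(methoxymethoxy)phenyl]propan-1-one
Conditions: MOMCl (2.2 equiv), iPr2NEt, CH2Cl2, 0 °C to rt
Reagents that add atoms: chloromethyl methyl ether, COCCl
Why: Base-mediated O-alkylation (MOM acetal formation) stops at the bis-ether because the last ortho hydroxyl is hydrogen-bonded to the ketone and much less nucleophilic, and the two ortho hydroxyls are equivalent, so only one product can arise.

Step 3
Reactants: 4 1-[2-hydroxy-4,6-bis(methoxymethoxy)phenyl]propan-1-one; 5 3-chloro-3-methylbut-1-yne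
Product: 6 1-[2,4-bis(methoxymethoxy)-6-[(2-methylbut-3-yn-2-yl)oxy]phenyl]propan-1-one
Conditions: CuCl2·2H2O (2 mol %), DBU, MeCN, 0 °C to rt
Reagents that add atoms: none
Why: Copper-catalysed propargylic etherification: DBU frees the phenoxide from its hydrogen bond, and the copper acetylide of 5 ionises to an allenylidene-type electrophile that is attacked at the tertiary carbon, a reaction type established for electron-poor and ortho-substituted phenols.

Step 4
Reactants: 6 1-[2,4-bis(methoxymethoxy)-6-[(2-methylbut-3-yn-2-yl)oxy]phenyl]propan-1-one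
Product: 7 1-[2,4-bis(methoxymethoxy)-6-[(2-methylbut-3-en-2-yl)oxy]phenyl]propan-1-one
Conditions: H2 (1 atm), Pd/CaCO3 poisoned with Pb(OAc)2 (Lindlar catalyst), quinoline, EtOAc, rt
Reagents that add atoms: none
Why: Lindlar semihydrogenation stops at the terminal alkene because the poisoned palladium surface binds the alkyne far better than the alkene, and the ketone, MOM and aryl ether groups are inert.

Step 5
Reactants: 7 1-[2,4-bis(methoxymethoxy)-6-[(2-methylbut-3-en-2-yl)oxy]phenyl]propan-1-one
Product: 9 3,5-bis(methoxymethoxy)-2-(3-methylbut-2-en-1-yl)-6-propanoylphenyl acetate, via ortho-prenylphenol 8 (not isolated)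
Conditions: xylenes, 130 °C; cool to rt, then Ac2O, Et3N, DMAP (cat.)
Reagents that add atoms: acetic anhydride, CC(=O)OC(C)=O
Why: Aromatic Claisen rearrangement: the [3,3] shift, accelerated by the gem-dimethyl group, can end productively only at the one hydrogen-bearing ortho carbon and turns the 1,1-dimethylallyl unit into a prenyl group, after which acetylation in the same flask shields the phenol from the oxidant of step 6.

Step 6
Reactants: 9 3,5-bis(methoxymethoxy)-2-(3-methylbut-2-en-1-yl)-6-propanoylphenyl acetate
Product: 10 2-{[(2R)-3,3-dimethyloxiran-2-yl]methyl}-3,5-bis(methoxymethoxy)-6-propanoylphenyl acetate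
Conditions: D-fructose-derived Shi ketone (30 mol %), KHSO5 (as 2KHSO5·KHSO4·K2SO4), K2CO3, Bu4NHSO4, Na2B4O7–Na2H2(edta) buffer, MeCN–CH2(OMe)2–H2O, 0 °C
Reagents that add atoms: potassium peroxymonosulfate, [K+].[O-]S(=O)(=O)OO
Why: Shi asymmetric epoxidation: the chiral dioxirane attacks the electron-rich trisubstituted alkene through the spiro transition state, and the D-fructose-derived ketone is the enantiomer that gives the (R)-epoxide for this substitution pattern, while the acylated and acetylated arene is spared.

Step 7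
Reactants: 10 2-{[(2R)-3,3-dimethyloxiran-2-yl]methyl}-3,5-bis(methoxymethoxy)-6-propanoylphenyl acetate
Product: 12 1-[(2S)-2-(2-hydroxypropan-2-yl)-4,6-bis(methoxymethoxy)-2,3-dihydro-1-benzofuran-7-yl]propan-1-one, via epoxy phenol 11 (not isolated)
Conditions: K2CO3 (0.3 equiv), MeOH, rt
Reagents that add atoms: none
Why: Methanolysis of the aryl acetate releases a phenoxide that opens the epoxide by 5-exo-tet SN2 attack at the secondary carbon, which inverts (R) to (S) at C2 and leaves the oxygen on the tertiary carbon, while the basic medium disfavours the 6-endo path through tertiary cation character.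

Step 8
Reactants: 12 1-[(2S)-2-(2-hydroxypropan-2-yl)-4,6-bis(methoxymethoxy)-2,3-dihydro-1-benzofuran-7-yl]propan-1-one; 13 acetaldehyde
Product: 14 3-hydroxy-1-[(2S)-2-(2-hydroxypropan-2-yl)-4,6-bis(methoxymethoxy)-2,3-dihydro-1-benzofuran-7-yl]-2-methylbutan-1-one (diastereomers at the two new chain carbons)
Conditions: LiN(iPr)2 (2.2 equiv), THF, −78 °C; MeCHO; aq NH4Cl at −78 °C
Reagents that add atoms: none
Why: Lithium enolate aldol addition: the first equivalent of base takes the alcohol proton and the second forms the ketone enolate, which adds to acetaldehyde, and the two new stereocentres need no control because both are erased in step 9.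

Step 9
Reactants: 14 3-hydroxy-1-[(2S)-2-(2-hydroxypropan-2-yl)-4,6-bis(methoxymethoxy)-2,3-dihydro-1-benzofuran-7-yl]-2-methylbutan-1-one
Product: 16 (2E)-1-[(2S)-2-(2-hydroxypropan-2-yl)-4,6-bis(methoxymethoxy)-2,3-dihydro-1-benzofuran-7-yl]-2-methylbut-2-en-1-one, via β-acetoxy ketone 15 (not isolated)
Conditions: Ac2O (1.2 equiv), Et3N, DMAP (cat.), CH2Cl2, 0 °C; then DBU, rt
Reagents that add atoms: none
Why: The secondary alcohol is acetylated much faster than the tertiary one, and DBU then expels acetate by E1cB elimination to give the thermodynamically preferred (E)-enone, in which the β-methyl group points away from the carbonyl group.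

Step 10
Reactants: 16 (2E)-1-[(2S)-2-(2-hydroxypropan-2-yl)-4,6-bis(methoxymethoxy)-2,3-dihydro-1-benzofuran-7-yl]-2-methylbut-2-en-1-one
Product: 17 (2S)-1-[(2S)-2-(2-hydroxypropan-2-yl)-4,6-bis(methoxymethoxy)-2,3-dihydro-1-benzofuran-7-yl]-2-methylbutan-1-one
Conditions: [Ir(cod)((S)-tBu-PHOX)]B[3,5-(CF3)2C6H3]4 (2 mol %), H2 (20 bar), toluene, rt
Reagents that add atoms: none
Why: Under H2 the monovalent iridium precatalyst sheds cyclooctadiene and becomes a cationic trivalent iridium dihydride that binds 16 through Cα=Cβ and the ketone oxygen, and migratory insertion followed by reductive elimination places both hydrogens on the same alkene face, making the Cα–H and Cβ–H bonds. The closest known reaction type is the iridium phosphine–oxazoline hydrogenation of acyclic α-alkyl α,β-unsaturated aryl ketones. No ring is closed and no skeletal bond is formed. The new Cα centre is controlled by the ligand: the tert-butyl group on the oxazoline blocks one quadrant, so the chelated (E)-enone can offer only one enantioface, and the C2 centre, five bonds away, should have no influence. Preference for C=C over C=O is inherent in this catalyst class, and the substrate secures the rest, since Cα=Cβ is its only alkene (the isopropenyl carbons are still C(OH)Me2), its geometry is uniformly E, and O1 and the C6 oxygen are both capped so that no oxa-Michael closure to a chromanone can compete. The medium is neutral and aprotic, so the enolisable centre should persist once formed.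

Step 11
Reactants: 17 (2S)-1-[(2S)-2-(2-hydroxypropan-2-yl)-4,6-bis(methoxymethoxy)-2,3-dihydro-1-benzofuran-7-yl]-2-methylbutan-1-one
Product: 18 (2S)-1-[(2S)-4,6-bis(methoxymethoxy)-2-(prop-1-en-2-yl)-2,3-dihydro-1-benzofuran-7-yl]-2-methylbutan-1-one
Conditions: Burgess reagent (methyl N-(triethylammoniosulfonyl)carbamate), toluene, 60 °C
Reagents that add atoms: none
Why: Burgess dehydration: the tertiary sulfamate ester collapses by a syn (Ei) elimination that takes one of six unhindered methyl hydrogens rather than the lone C2–H, as known for 2-(2-hydroxypropan-2-yl)dihydrobenzofurans, and the near-neutral aprotic medium leaves Cα and C2 untouched.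

Step 12
Reactants: 18 (2S)-1-[(2S)-4,6-bis(methoxymethoxy)-2-(prop-1-en-2-yl)-2,3-dihydro-1-benzofuran-7-yl]-2-methylbutan-1-one
Product: 19 (2S)-1-[(2S)-4,6-dihydroxy-2-(prop-1-en-2-yl)-2,3-dihydro-1-benzofuran-7-yl]-2-methylbutan-1-one
Conditions: HCl (0.5 M in MeOH), 30 °C
Reagents that add atoms: none
Why: Acid-catalysed acetal exchange with methanol frees both phenols, while dilute acid near room temperature should be too weak to protonate an alkene deactivated by its allylic aryloxy group or to enolise the hindered α-branched ketone at a competitive rate.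

Step 13
Reactants: 19 (2S)-1-[(2S)-4,6-dihydroxy-2-(prop-1-en-2-yl)-2,3-dihydro-1-benzofuran-7-yl]-2-methylbutan-1-one; 20 N,N-dimethylmethyleneiminium iodide (Eschenmoser's salt)
Product: 21 (2S)-1-[(2S)-5-[(dimethylamino)methyl]-4,6-dihydroxy-2-(prop-1-en-2-yl)-2,3-dihydro-1-benzofuran-7-yl]-2-methylbutan-1-one
Conditions: CH2Cl2, 0 °C to rt; aq NaHCO3
Reagents that add atoms: none
Why: Mannich-type electrophilic aminomethylation: C5, flanked by two hydroxyls, is the only unsubstituted ring carbon, so the iminium ion has a single site of attack and no added acid or base is needed.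

Step 14
Reactants: 22 pentan-3-one
Product: 23 trimethyl(pent-2-en-3-yloxy)silane
Conditions: Me3SiOSO2CF3, Et3N, CH2Cl2, 0 °C
Reagents that add atoms: trimethylsilyl trifluoromethanesulfonate, C[Si](C)(C)OS(=O)(=O)C(F)(F)F
Why: Soft enolisation and O-silylation of a symmetrical ketone gives one constitutional silyl enol ether, whose alkene geometry is of no consequence.

Step 15
Reactants: 23 trimethyl(pent-2-en-3-yloxy)silane; 24 malonyl dichloride
Product: 25 6-ethyl-4-hydroxy-5-methyl-2H-pyran-2-one
Conditions: Et2O, −78 °C to rt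
Reagents that add atoms: none
Why: C-acylation of the silyl enol ether by one acyl chloride group, followed by O-acylation of the resulting diketone enol by the other (six-membered lactonisation), is the established malonyl dichloride route to 4-hydroxypyran-2-ones and places methyl at C5 and ethyl at C6.

Step 16
Reactants: 21 (2S)-1-[(2S)-5-[(dimethylamino)methyl]-4,6-dihydroxy-2-(prop-1-en-2-yl)-2,3-dihydro-1-benzofuran-7-yl]-2-methylbutan-1-one; 25 6-ethyl-4-hydroxy-5-methyl-2H-pyran-2-one
Product: 27 3-({(2S)-4,6-dihydroxy-7-[(2S)-2-methylbutanoyl]-2-(prop-1-en-2-yl)-2,3-dihydro-1-benzofuran-5-yl}methyl)-6-ethyl-4-hydroxy-5-methyl-2H-pyran-2-one, via ortho-quinone methide 26 (not isolated)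
Conditions: 25 (1.3 equiv), 1,4-dioxane, 80 °C
Reagents that add atoms: none
Why: The acidic pyranone protonates the benzylic amine, dimethylamine leaves to give the ortho-quinone methide, and C3 of the 4-hydroxypyranone adds in a Michael reaction with rearomatisation, a known way to methylene-bridged acylphloroglucinol–pyranone dimers that creates no stereocentre and, with the phenol ionised rather than the ketone, should not disturb Cα.

**Compound list**

1 | phloroglucinol | Oc1cc(O)cc(O)c1 | starting material
2 | propanoyl chloride | CCC(=O)Cl | starting material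
3 | 1-(2,4,6-trihydroxyphenyl)propan-1-one | CCC(=O)c1c(O)cc(O)cc1O | intermediate
4 | 1-[2-hydroxy-4,6-bis(methoxymethoxy)phenyl]propan-1-one | CCC(=O)c1c(O)cc(OCOC)cc1OCOC | intermediate
5 | 3-chloro-3-methylbut-1-yne | CC(C)(Cl)C#C | starting material
6 | 1-[2,4-bis(methoxymethoxy)-6-[(2-methylbut-3-yn-2-yl)oxy]phenyl]propan-1-one | CCC(=O)c1c(OCOC)cc(OCOC)cc1OC(C)(C)C#C | intermediate
7 | 1-[2,4-bis(methoxymethoxy)-6-[(2-methylbut-3-en-2-yl)oxy]phenyl]propan-1-one | CCC(=O)c1c(OCOC)cc(OCOC)cc1OC(C)(C)C=C | intermediate
8 | 1-[2-hydroxy-4,6-bis(methoxymethoxy)-3-(3-methylbut-2-en-1-yl)phenyl]propan-1-one | CCC(=O)c1c(O)c(CC=C(C)C)c(OCOC)cc1OCOC | intermediate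
9 | 3,5-bis(methoxymethoxy)-2-(3-methylbut-2-en-1-yl)-6-propanoylphenyl acetate | CCC(=O)c1c(OC(C)=O)c(CC=C(C)C)c(OCOC)cc1OCOC | intermediate
10 | 2-{[(2R)-3,3-dimethyloxiran-2-yl]methyl}-3,5-bis(methoxymethoxy)-6-propanoylphenyl acetate | CC1(C)O[C@@H]1Cc2c(OC(C)=O)c(C(=O)CC)c(OCOC)cc2OCOC | intermediate
11 | 1-[3-{[(2R)-3,3-dimethyloxiran-2-yl]methyl}-2-hydroxy-4,6-bis(methoxymethoxy)phenyl]propan-1-one | CC1(C)O[C@@H]1Cc2c(O)c(C(=O)CC)c(OCOC)cc2OCOC | intermediate
12 | 1-[(2S)-2-(2-hydroxypropan-2-yl)-4,6-bis(methoxymethoxy)-2,3-dihydro-1-benzofuran-7-yl]propan-1-one | CC(C)(O)[C@@H]1Cc2c(OCOC)cc(OCOC)c(C(=O)CC)c2O1 | intermediate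
13 | acetaldehyde | CC=O | starting material
14 | 3-hydroxy-1-[(2S)-2-(2-hydroxypropan-2-yl)-4,6-bis(methoxymethoxy)-2,3-dihydro-1-benzofuran-7-yl]-2-methylbutan-1-one (chain diastereomers) | CC(C)(O)[C@@H]1Cc2c(OCOC)cc(OCOC)c(C(=O)C(C)C(C)O)c2O1 | intermediate
15 | 4-[(2S)-2-(2-hydroxypropan-2-yl)-4,6-bis(methoxymethoxy)-2,3-dihydro-1-benzofuran-7-yl]-3-methyl-4-oxobutan-2-yl acetate (chain diastereomers) | CC(C)(O)[C@@H]1Cc2c(OCOC)cc(OCOC)c(C(=O)C(C)C(C)OC(C)=O)c2O1 | intermediate
16 | (2E)-1-[(2S)-2-(2-hydroxypropan-2-yl)-4,6-bis(methoxymethoxy)-2,3-dihydro-1-benzofuran-7-yl]-2-methylbut-2-en-1-one | CC(C)(O)[C@@H]1Cc2c(OCOC)cc(OCOC)c(C(=O)/C(C)=C/C)c2O1 | intermediate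
17 | (2S)-1-[(2S)-2-(2-hydroxypropan-2-yl)-4,6-bis(methoxymethoxy)-2,3-dihydro-1-benzofuran-7-yl]-2-methylbutan-1-one | CC(C)(O)[C@@H]1Cc2c(OCOC)cc(OCOC)c(C(=O)[C@@H](C)CC)c2O1 | intermediate
18 | (2S)-1-[(2S)-4,6-bis(methoxymethoxy)-2-(prop-1-en-2-yl)-2,3-dihydro-1-benzofuran-7-yl]-2-methylbutan-1-one | C=C(C)[C@@H]1Cc2c(OCOC)cc(OCOC)c(C(=O)[C@@H](C)CC)c2O1 | intermediate
19 | (2S)-1-[(2S)-4,6-dihydroxy-2-(prop-1-en-2-yl)-2,3-dihydro-1-benzofuran-7-yl]-2-methylbutan-1-one | C=C(C)[C@@H]1Cc2c(O)cc(O)c(C(=O)[C@@H](C)CC)c2O1 | intermediate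
20 | N,N-dimethylmethyleneiminium iodide | C=[N+](C)C.[I-] | starting material
21 | (2S)-1-[(2S)-5-[(dimethylamino)methyl]-4,6-dihydroxy-2-(prop-1-en-2-yl)-2,3-dihydro-1-benzofuran-7-yl]-2-methylbutan-1-one | C=C(C)[C@@H]1Cc2c(O)c(CN(C)C)c(O)c(C(=O)[C@@H](C)CC)c2O1 | intermediate
22 | pentan-3-one | CCC(=O)CC | starting material
23 | trimethyl(pent-2-en-3-yloxy)silane | CC=C(CC)O[Si](C)(C)C | intermediate
24 | malonyl dichloride | O=C(Cl)CC(=O)Cl | starting material
25 | 6-ethyl-4-hydroxy-5-methyl-2H-pyran-2-one | CCc1oc(=O)cc(O)c1C | intermediate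
26 | (2S)-6-hydroxy-5-methylidene-7-[(2S)-2-methylbutanoyl]-2-(prop-1-en-2-yl)-2,3-dihydro-1-benzofuran-4(5H)-one | C=C(C)[C@@H]1CC2=C(O1)C(C(=O)[C@@H](C)CC)=C(O)C(=C)C2=O | intermediate
27 | 3-({(2S)-4,6-dihydroxy-7-[(2S)-2-methylbutanoyl]-2-(prop-1-en-2-yl)-2,3-dihydro-1-benzofuran-5-yl}methyl)-6-ethyl-4-hydroxy-5-methyl-2H-pyran-2-one | C=C(C)[C@@H]1Cc2c(O)c(Cc3c(O)c(C)c(CC)oc3=O)c(O)c(C(=O)[C@@H](C)CC)c2O1 | target

**Step count**

Total step count: 16.
Longest linear sequence: 14 (steps 1 to 13, then step 16). Steps 14 and 15 form the pyranone branch.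

**Steps most likely to fail**

Step 10. Facial discrimination may be insufficient, because the di-ortho-substituted aryl ketone is twisted away from the geometry on which the ligand model rests. The catalyst may also be slowed by coordination of the MOM oxygens and the free hydroxyl. The fallback sets out from 16 and comes back at 17. It gives up catalyst control in favour of separation with recycling. Hydrogenation of 16 over Pd/C (H2, 1 atm, EtOAc) would give 17 together with its side-chain epimer (2R)-1-[(2S)-2-(2-hydroxypropan-2-yl)-4,6-bis(methoxymethoxy)-2,3-dihydro-1-benzofuran-7-yl]-2-methylbutan-1-one F1. Because C2 is already fixed, the two are diastereomers and should be separable by preparative HPLC on a cellulose-based phase. F1 is re-equilibrated at Cα with catalytic DBU in toluene and returned to the separation, so the material converges on 17.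

Step 3. O-alkylation of the hydrogen-bonded phenol, which lies next to the acyl group, may be sluggish and may be outrun by loss of HCl from the tertiary chloride. The fallback sets out from 3 and comes back at 8. It forms the aryl–prenyl bond directly instead of through an ether. C-prenylation of 3 with 1-bromo-3-methylbut-2-ene in aqueous KOH at 0 °C would give 1-[2,4,6-trihydroxy-3-(3-methylbut-2-en-1-yl)phenyl]propan-1-one F2. MOMCl (2 equiv) with iPr2NEt should then cap the para hydroxyl and the less hindered ortho hydroxyl. The hydroxyl wedged between the prenyl and acyl groups stays hydrogen-bonded and free, and this product is phenol 8. Phenol 8 is acetylated as in the second half of step 5 and the route resumes at 9.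

Step 12. The acid may add methanol or HCl across the isopropenyl group, and acid-catalysed enolisation may erode Cα during a slow acetal cleavage. The fallback sets out from 17 and comes back at 19, changing the protecting groups before the alkene exists.
- The MOM groups of 17 are removed with HCl in MeOH while the side arm is still a robust tertiary alcohol. This gives (2S)-1-[(2S)-4,6-dihydroxy-2-(2-hydroxypropan-2-yl)-2,3-dihydro-1-benzofuran-7-yl]-2-methylbutan-1-one F3.
- Ac2O in pyridine acetylates only the two phenols, giving (2S)-2-(2-hydroxypropan-2-yl)-7-[(2S)-2-methylbutanoyl]-2,3-dihydro-1-benzofuran-4,6-diyl diacetate F4.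
- Burgess dehydration as in step 11 gives (2S)-7-[(2S)-2-methylbutanoyl]-2-(prop-1-en-2-yl)-2,3-dihydro-1-benzofuran-4,6-diyl diacetate F5.
- Brief methanolysis (catalytic K2CO3, MeOH, 0 °C), in which the emerging phenoxide protects the ketone from enolisation, delivers 19 without the alkene ever meeting acid.

**Further compounds**

F1 | step 10 | (2R)-1-[(2S)-2-(2-hydroxypropan-2-yl)-4,6-bis(methoxymethoxy)-2,3-dihydro-1-benzofuran-7-yl]-2-methylbutan-1-one | CC(C)(O)[C@@H]1Cc2c(OCOC)cc(OCOC)c(C(=O)[C@H](C)CC)c2O1
F2 | step 3 | 1-[2,4,6-trihydroxy-3-(3-methylbut-2-en-1-yl)phenyl]propan-1-one | CCC(=O)c1c(O)cc(O)c(CC=C(C)C)c1O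
F3 | step 12 | (2S)-1-[(2S)-4,6-dihydroxy-2-(2-hydroxypropan-2-yl)-2,3-dihydro-1-benzofuran-7-yl]-2-methylbutan-1-one | CC(C)(O)[C@@H]1Cc2c(O)cc(O)c(C(=O)[C@@H](C)CC)c2O1
F4 | step 12 | (2S)-2-(2-hydroxypropan-2-yl)-7-[(2S)-2-methylbutanoyl]-2,3-dihydro-1-benzofuran-4,6-diyl diacetate | CC(C)(O)[C@@H]1Cc2c(OC(C)=O)cc(OC(C)=O)c(C(=O)[C@@H](C)CC)c2O1
F5 | step 12 | (2S)-7-[(2S)-2-methylbutanoyl]-2-(prop-1-en-2-yl)-2,3-dihydro-1-benzofuran-4,6-diyl diacetate | C=C(C)[C@@H]1Cc2c(OC(C)=O)cc(OC(C)=O)c(C(=O)[C@@H](C)CC)c2O1
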